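At 5.00 d the noon flask shows E at 52.9% and solid Q at 0%, so a leftover of 47.1% of the charge appears in no reading, and two chemists dispute what it means for this flask.

common to all: Q 10 mM

| flask | temperature | remark | time |
|---|---|---|---|
| noon | 35 °C | the very flask that is asked about, followed so far |  |
| autumn | 20 °C | run made earlier |  |
| flask | 35 °C |  | 8.0 d |

- noon (time / d: E / %, Q / %): 0.250: 0.4, 82.5; 0.833: 9.7, 48.7; 1.25: 19.6, 26.8; 2.08: 38.5, 0; 3.00: 47.1, 0; 4.00: 50.7, 0; 5.00: 52.9, 0
- autumn (time / d: E / %, Q / %): 0.500: 0.5, 68.0; 1.67: 3.9, 22.6; 2.50: 7.9, 0.4; 4.00: 15.2, 0; 6.00: 21.7, 0.1; 8.00: 24.9, 0.1; 10.0: 27.8, 0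

(standard deviation of a reading: 0.3 percentage points)

- Sunday's: at 8.0 d raise the temperature by 10 K, then wait 15 d
- Monday's: at 8.0 d take out 90% of the E then present, then wait 15 d
- Saturday's: change nothing and wait 15 d more

- solid, in amounts per volume of the solution: Q
- E taken out counts as made
- at the start none of Q is in solution

1. E, in percent of the Q first charged, at 8.0 d
2. the option that brings most further E ("none" if no option brings more than 2 percentage points) (Sunday's / Monday's / Saturday's / none)
3. E present, with what was taken out counted in, in percent of the Q first charged, after Sunday's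
4. E present, with what was taken out counted in, in percent of the Q first charged, after Monday's

The first chemist reads a ceiling, which is thermodynamic control: the leftover stands in balance with E. In the noon run E gained 8.6 percentage points from 2.08 d to 3.00 d, but 2.2 points in the last interval, and her words are “Reversible Q⇌E fits with a nearly constant forward constant”. So the forecast is hers: 55.8% now, 68% after Sunday's, 77% after Monday's, and the best option Monday's.

The second chemist, whose reckoning this is, reads kinetic control. That last gain stands against a scatter of 0.3 points, so E is still climbing and the question is how fast the clock runs. She compares two steep stretches. E rose 9.9 points in 0.417 d at 35 °C, and 7.3 points in 1.50 d at 20 °C, a ratio in speed of 4.88. In logarithms that is 0.688 powers of ten over 15.0 K, hence 0.459 per 10 K, which gives 2.88. This is the speed factor, the multiple of the pace of E per 10 K of warming. Sunday's 15 d therefore count as 43.2 d at 35 °C, which is longer than Saturday's wait. Taking out E changes no clock, so she expects Monday's to gain what Saturday's gains.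

The flask gives 56.9%, then 81.1% after Sunday's and 69.1% after Monday's, so the best option is Sunday's. The gains are 24 points for Sunday's and 12 points for Monday's, with 12 points for Saturday's. The ceiling keeps its region: from 4.46 d to 12.9 d, E lies within 5 points of its value at 8.0 d.

    D → Z (k = 0.0330 h⁻¹, Ea = 105 kJ mol⁻¹)
    Z → E (k = 0.650 h⁻¹, Ea = 106 kJ mol⁻¹)
    D ⇌ G (K = 2.10, k = 0.0260 h⁻¹, Ea = 96.0 kJ mol⁻¹, ΔH = −22.0 kJ mol⁻¹)
    G ⇌ L (K = 2.20, k = 0.0310 h⁻¹, Ea = 101 kJ mol⁻¹, ΔH = −33.0 kJ mol⁻¹)
    Q ⇌ D, rate k5*(cs5 - [D]) while solid is left; crystals form when [D] > cs5 (solubility = 9.80 mM, k = 0.0320 h⁻¹)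
    2 D → X (k = 2.60 M⁻¹ h⁻¹, Ea = 64.0 kJ mol⁻¹)
    (constants at 35 °C)

In the noon flask Q dissolved into D, half of that turnover done by 0.810 d, and D ran through Z to E and also into G, L and X. In that flask at 8.00 d, with solid Q at 0%, G and L together held 23.4%, and at 80.0 d they held 0.866% while E stood at 80.6%. The speed factor 2.88 also runs downward: the repeat of the flask at 10 °C lies 2.50 steps of 10 K below 35 °C, so its 8.0 d count as 0.568 d at 35 °C. The noon run showed E at 0.4% by 0.250 d and at 9.7% by 0.833 d, and the repeat at 10 °C gave 6.93%.

The numbers in the tables are calculated for an exercise; the scatter is artificial.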